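**Remark on the chemistry (assumption):** gibberellin numbering (C1–C19, C20 absent) is used for every intermediate, and the sense of the chiral-base deprotonation in step 2 is assumed to follow the 4-tert-butylcyclohexanone case, where the (R,R)-amide gives the (S)-enol ether; if it is reversed, the (R,R)-amide is used instead.

## Analysis of the target

The target, the gibberellin that carries the number 93 in the A series, is a 20-nor-ent-gibberellane in which ring A (cyclohexane) and ring B (cyclopentane) share C5–C10 and ring B is fused through C8–C9 to a bicyclo[3.2.1]octane (rings C and D) carrying the bridgehead 13-hydroxyl and the 16-methylene group. A γ-lactone from C19 (on C4) to the oxygen on C10 bridges the α face of ring A. There are ten stereocentres (C1, C2, C3, C4, C5, C6, C8, C9, C10, C13), three of them quaternary (C4, C8, C10), and C4 and C10 both flank C5. H5, H9, the C7 carboxyl, the 1-hydroxyl and the 2,3-oxirane lie on the β face and the lactone on the α face, so rings A and B are trans-fused, while C15 and H9 are syn across C8–C9. The sensitive groups are the cis epoxy alcohol, the tertiary allylic 13-ol next to the exocyclic alkene (prone to acid-induced skeletal shifts), the bridged lactone and the free acid. The difficulty is to build two quaternary centres around a trans ring fusion and then place three contiguous oxygens on one face of ring A. The strategy rests on one feature: C10 (oxygenated), C1, C2 and C3 form a four-carbon diene unit, C4–C5 a two-carbon unit carrying the C19 carbonyl and the C18 methyl, and the two are joined by C9–C8–C6, so rings A and B map onto one tethered [4+2] array.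

## Retrosynthetic reasoning

The C7 carboxyl of the target gibberellin 37 is taken back to the primary alcohol of triol 35, and 35 to its bis-silyl ether 34. The acid is made last so that no free carboxyl has to be carried through organometallic or oxidative steps.

The two C–O bonds of the oxirane in 34 are cut to give the 2-ene of allylic alcohol 33. The 1β-hydroxyl sits next to the alkene and can deliver oxygen to its own face, which is the face the target needs.

The C1–O bond of 33 is exchanged for a C3–S bond with the alkene moved to C1–C2 (sulfide 30). C1 and C3 are the two ends of one allyl unit, so a sulfoxide–sulfenate shift carries β-sulfur at C3 to β-oxygen at C1. Sulfur at C3 is also what a thio-substituted diene leaves behind.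

The lactone C19–O bond of 30 is cut to the methyl ester and C10 silyl ether of tetracycle 28. Both groups are on the α face, 1,3 to each other, so ring closure only needs the silyl group to be removed.

The key disconnection cuts C3–C4 and C5–C10 of 28 and opens rings A and B together to triene 27. These two bonds create both quaternary centres of ring A without an enolate alkylation, and the cut leaves rings C and D, with C6, C8 and C9 already set, as the tether. The forward reaction must give the trans ring fusion and add to the correct face of the diene.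

Triene 27 is the γ-enolisation product of enone 26. Cutting C10–C1 of 26 gives aldehyde 19 and vinyl iodide 24, which comes from propargyl bromide 20 and thiophenol 21 via sulfide 22. This places the sulfur and the E-alkene in a small fragment that is joined late.

The C4=C5 bond of 19 (through alcohol 18) is cut to lactol 16 and phosphonate 17. Lactol 16 comes from lactone 15, in which C5 is the carbonyl and C10 the alkoxy carbon, so one ring supplies both arms in the correct oxidation states.

The C6–C7 bond of 15 (through diol 14) is cut to lactone 12 and formaldehyde 13. The cut is made here because C6 is then the α-carbon of a lactone locked onto the rigid bicyclooctane, so its configuration is set by cyclic, not acyclic, control.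

The C13–C16 bond of 12 is cut to alkynyl ketone 11. A ketyl at C13 and a propargyl group on C8 can only close ring D in one way, and the tertiary alcohol and exocyclic alkene appear together.

The lactone of 11 is opened to ester and silyl ether 9, and the C8–C15 bond of 9 is cut to enone 7 and allenylstannane 8. Conjugate addition to a 4-substituted cyclohexenone occurs anti to the C9 substituent, which gives the C8/C9 relationship of the target.

The C8–C6 bond of 7 is cut, via enol ether 6, to enone 4 and ketene acetal 5. Addition followed by dehydrogenation puts the acetate arm on C8 while keeping the enone.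

Enone 4 is traced through enol ether 3 to the prochiral ketone 2 and the commercial alcohol 1. One enantioselective deprotonation fixes C9, and every later centre is derived from it.

## Alternatives that were turned down

Alternative 1: Here the C6–C8 bond of ring B is traced back to the C7–C8 bond of a kaurane, so the whole skeleton with the 13-hydroxyl is taken from steviol A1. In the forward step a cytochrome P450 kaurenoic acid oxidase oxidises steviol A1 at C7 and C6 and induces a 1,2-shift of C8 from C7 to C6, extruding C7 as the carboxyl and giving the ring-contracted C20 gibberellin diacid A2, the 13-hydroxylated member of the A series with the number 53. In its favour, A1 is cheap and enantiopure, and the enzyme sets C6 and C8 and forms ring B in one operation. For the C/D half this is stronger than anything in the chosen route. Against it, A2 still carries the C20 methyl on C10 and has no ring A oxygen. Removing an unactivated angular methyl with lactone formation, then hydroxylating C1 and oxidising C2–C3, has no selective chemical solution. It would need further membrane-bound oxidases whose availability and selectivity for this pattern cannot be argued from structure. The chosen strategy needs about eighteen steps to reach its key precursor, but it controls the ring A oxygens chemically through the C3 sulfur and the C10 oxygen that the cycloaddition installs.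

Alternative 2: Ring C is cut at C8–C14 and C9–C11. In the forward step 2-(trimethylsilyloxy)buta-1,3-diene A4 adds to the β-propargyl cyclopentenone A3 under a strong silyl triflimide Lewis acid, giving the cis-hydrindanone silyl enol ether A5. In its favour, quaternary C8, C9 and the C13 oxygen are made in one cycloaddition, anti to the C6 substituent, and the propargyl group is ready for ring D. For C8 this is clearly shorter than the two conjugate additions used here. Against it, the β,β-disubstituted cyclopentenone A3 is a poor dienophile, so the addition of diene A4 depends on very strong activation in the presence of an alkyne. More importantly, A5 leaves all of ring A unsolved. C10 must still become a quaternary carbinol and C4 a quaternary ester carbon on either side of C5, with a trans fusion, which means successive carbonyl additions and alkylations at crowded centres. The chosen strategy is longer in the C/D sector but forms C4, C10, C5 and C3 together in one step and keeps a handle for the 1-hydroxyl.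

Alternative 3: The three C–O bonds of ring A are cut at the very end. In the forward step a sensitised photooxygenation (ene reaction) of the 1-ene lactone A6 puts a hydroperoxy group on C1 and moves the alkene to C2–C3, and a titanium alkoxide in the same flask transfers the outer oxygen to that alkene, giving the 16-oxo-17-nor epoxy alcohol A7. In its favour, one flask installs all three oxygens with the cis relationship, and the lactone forces attack from the β face. For ring A oxidation it is as short as, or shorter than, the sulfoxide shift plus epoxidation used here. Against it, it is only an endgame and presupposes the complete tetracycle of A6. The cis-disubstituted 1-ene of A6 is a slow ene substrate. The 16-methylene group must be masked as a ketone because it would compete, so A7 still needs an olefination after the epoxy alcohol is in place, followed by ester hydrolysis. The chosen strategy takes the C1 configuration from a stereocentre set in the cycloaddition, carries the 16-ene throughout and leaves only redox steps after ring A is oxidised.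

Key step: step 19

## Route

Step 1
Reactants: 1 4-(hydroxymethyl)cyclohexan-1-one
Product: 2 4-[(tert-butyldiphenylsilyloxy)methyl]cyclohexan-1-one
Conditions: t-BuPh2SiCl, imidazole, DMF, 0 °C to rt
Reagents that add atoms: tert-butyl(chloro)diphenylsilane, CC(C)(C)[Si](Cl)(c1ccccc1)c1ccccc1
Why: Standard silylation of a primary alcohol; the bulky silyl ether is chosen because it must survive a lithium amide, Pd(OAc)2 and TiCl4 before fluoride removes it.

Step 2
Reactants: 2 4-[(tert-butyldiphenylsilyloxy)methyl]cyclohexan-1-one
Product: 3 (R)-tert-butyldiphenyl{[4-(trimethylsilyloxy)cyclohex-3-en-1-yl]methoxy}silane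
Conditions: lithium (S,S)-bis(1-phenylethyl)amide (from the amine and n-BuLi), LiCl, Me3SiCl present in the flask, THF, −100 °C
Reagents that add atoms: chlorotrimethylsilane, C[Si](C)(C)Cl
Why: Enantioselective deprotonation of a prochiral 4-substituted cyclohexanone by a C2-symmetric chiral lithium amide with internal silyl quench; the base removes one of the two enantiotopic axial α-protons, so the ring carbon that becomes C9 turns stereogenic with the (R) configuration.

Step 3
Reactants: 3 (R)-tert-butyldiphenyl{[4-(trimethylsilyloxy)cyclohex-3-en-1-yl]methoxy}silane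
Product: 4 (R)-4-[(tert-butyldiphenylsilyloxy)methyl]cyclohex-2-en-1-one
Conditions: Pd(OAc)2 (1.05 equiv), MeCN, rt
Reagents that add atoms: none
Why: Saegusa–Ito oxidation; the oxa-allyl palladium species loses a β-hydride on the side fixed by the enol ether, so the alkene is placed without touching C9.

Step 4
Reactants: 4 (R)-4-[(tert-butyldiphenylsilyloxy)methyl]cyclohex-2-en-1-one; 5 1-(tert-butyldimethylsilyloxy)-1-methoxyethene
Product: 6 methyl 2-[(1S,6R)-3-(tert-butyldimethylsilyloxy)-6-[(tert-butyldiphenylsilyloxy)methyl]cyclohex-2-en-1-yl]acetate (the two side chains trans)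
Conditions: LiClO4 (cat.), CH2Cl2, rt
Reagents that add atoms: none
Why: Mukaiyama–Michael addition with silyl transfer gives the regiodefined enol ether needed for the next dehydrogenation; the acetate adds anti to the C9 substituent, which does not matter because C8 becomes sp2 in step 5.

Step 5
Reactants: 6 methyl 2-[(1S,6R)-3-(tert-butyldimethylsilyloxy)-6-[(tert-butyldiphenylsilyloxy)methyl]cyclohex-2-en-1-yl]acetate
Product: 7 methyl 2-[(6R)-6-[(tert-butyldiphenylsilyloxy)methyl]-3-oxocyclohex-1-en-1-yl]acetate
Conditions: Pd(OAc)2 (1.1 equiv), MeCN, 40 °C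
Reagents that add atoms: none
Why: Second Saegusa–Ito oxidation; β-hydride loss from C8 gives the 3,4-disubstituted enone, with the endocyclic enone favoured over the ester-conjugated isomer.

Step 6
Reactants: 7 methyl 2-[(6R)-6-[(tert-butyldiphenylsilyloxy)methyl]-3-oxocyclohex-1-en-1-yl]acetate; 8 tributyl(propa-1,2-dien-1-yl)stannane
Product: 9 methyl 2-[(1R,2R)-2-[(tert-butyldiphenylsilyloxy)methyl]-5-oxo-1-(prop-2-yn-1-yl)cyclohexyl]acetate (propargyl trans to the CH2OSi group)
Conditions: TiCl4, CH2Cl2, −78 °C
Reagents that add atoms: none
Why: Lewis-acid-promoted conjugate addition of an allenylstannane (SE2′) delivers a propargyl group to the β-carbon and makes C8 quaternary. Allylic 1,2-strain with the C8 side chain holds the C9 substituent pseudoaxial, and axial attack on the opposite face puts C15 trans to C10 and cis to H9.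

Step 7
Reactants: 9 methyl 2-[(1R,2R)-2-[(tert-butyldiphenylsilyloxy)methyl]-5-oxo-1-(prop-2-yn-1-yl)cyclohexyl]acetate
Product: 11 cis-fused keto δ-lactone (4a-propargyl-hexahydroisochromene-3,6-dione; propargyl cis to H9), via hydroxy ester 10 (not isolated)
Conditions: Bu4NF, THF, 0 °C to rt
Reagents that add atoms: none
Why: Fluoride desilylation; the C10 alkoxide closes onto the methyl ester because the acetate arm on C8 and C10 on C9 are cis, giving the cis-fused δ-lactone with C5 as carbonyl.

Step 8
Reactants: 11 cis-fused keto δ-lactone
Product: 12 tricyclic hydroxy lactone (bicyclo[3.2.1]octane with 13-OH and 16-methylene; δ-lactone C5(=O)–O–C10 across C8–C9)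
Conditions: SmI2 (2.5 equiv), HMPA, t-BuOH, THF, 0 °C
Reagents that add atoms: none
Why: Ketyl–alkyne radical cyclisation, 5-exo-dig: the C13 ketyl adds to C16 and the vinyl radical is reduced and protonated to the exocyclic alkene. The two-carbon bridge can only span one face, so C13 follows from C8; the lactone is not reduced under these conditions.

Step 9
Reactants: 12 tricyclic hydroxy lactone; 13 formaldehyde
Product: 14 C6-hydroxymethyl lactone diol (C7 on the face of C15, anti to C14)
Conditions: LiN(iPr)2 (2.3 equiv), THF, −78 °C; then gaseous CH2O, −78 to −40 °C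
Reagents that add atoms: none
Why: Aldol addition of the lactone enolate (the 13-alkoxide is a spectator) to formaldehyde. Ring D locks the lactone chair so that the C8–C14 bond is axial beside the enolate carbon, and the electrophile enters anti to it, which sets C6 with C7 on the face of C15.

Step 10
Reactants: 14 C6-hydroxymethyl lactone diol
Product: 15 bis-silyl lactone (C7–OTBS and C13–OTBS)
Conditions: t-BuMe2SiOTf (3 equiv), 2,6-lutidine, CH2Cl2, −78 to 0 °C
Reagents that add atoms: tert-butyldimethylsilyl triflate, CC(C)(C)[Si](C)(C)OS(=O)(=O)C(F)(F)F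
Why: Silyl triflate silylates the primary and the hindered tertiary bridgehead alcohol in one operation; no stereocentre is affected.

Step 11
Reactants: 15 bis-silyl lactone
Product: 16 lactol (C5 hemiacetal, anomeric mixture)
Conditions: iBu2AlH (1.2 equiv), CH2Cl2, −78 °C
Reagents that add atoms: none
Why: Partial reduction of a δ-lactone; the tetrahedral aluminate is stable at −78 °C and gives the lactol on work-up.

Step 12
Reactants: 16 lactol; 17 methyl 2-[bis(2,2,2-trifluoroethoxy)phosphoryl]propanoate
Product: 18 (Z)-enoate alcohol (C4=C5 Z, free C10 hydroxyl)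
Conditions: KN(SiMe3)2, 18-crown-6, THF, −78 to −20 °C
Reagents that add atoms: none
Why: Still–Gennari olefination of the open hydroxy-aldehyde form of the lactol; the trifluoroethyl phosphonate with a dissociated potassium counter-ion eliminates under kinetic control to the Z-trisubstituted enoate, and the α-centre C6 is not enolised at this temperature.

Step 13
Reactants: 18 (Z)-enoate alcohol
Product: 19 C10 aldehyde
Conditions: Dess–Martin periodinane, CH2Cl2, rt
Reagents that add atoms: none
Why: Dess–Martin oxidation of a primary alcohol; the non-basic conditions should leave C9, now α to a carbonyl, unepimerised.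

Step 14
Reactants: 20 propargyl bromide; 21 thiophenol
Product: 22 phenyl prop-2-yn-1-yl sulfide
Conditions: K2CO3, acetone, 0 °C to rt
Reagents that add atoms: none
Why: SN2 S-alkylation of the thiolate; the mild base avoids isomerisation to the allenyl sulfide.

Step 15
Reactants: 22 phenyl prop-2-yn-1-yl sulfide
Product: 24 (E)-(3-iodoprop-2-en-1-yl) phenyl sulfide, via alkenylzirconocene chloride 23 (not isolated)
Conditions: Cp2Zr(H)Cl, THF, rt; then I2, 0 °C
Reagents that add atoms: iodine, II
Why: Hydrozirconation is a syn addition with zirconium on the terminal carbon, and iodinolysis proceeds with retention, so the E-alkene is fixed.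

Step 16
Reactants: 19 C10 aldehyde; 24 (E)-(3-iodoprop-2-en-1-yl) phenyl sulfide
Product: 25 allylic alcohol (C10 carbinol, both epimers)
Conditions: CrCl2 (5 equiv), NiCl2 (2 mol %), DMSO–THF, rt
Reagents that add atoms: none
Why: Nozaki–Hiyama–Kishi coupling; the alkenylchromium reagent adds to the aldehyde only, leaving the enoate and silyl ethers, with retention of the E geometry. The new carbinol centre is removed in step 17.

Step 17
Reactants: 25 allylic alcohol
Product: 26 (E)-enone (C10 ketone, C1=C2, C3 bearing SPh)
Conditions: Dess–Martin periodinane, CH2Cl2, 0 °C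
Reagents that add atoms: none
Why: Dess–Martin oxidation of a secondary allylic alcohol; thioethers are tolerated by this oxidant.

Step 18
Reactants: 26 (E)-enone
Product: 27 triene: C10 trimethylsilyloxy 3-phenylthio diene on C9 and (Z)-2-methyl enoate arm on C8
Conditions: Me3SiOTf, Et3N, CH2Cl2, −78 to 0 °C
Reagents that add atoms: trimethylsilyl triflate, C[Si](C)(C)OS(=O)(=O)C(F)(F)F
Why: Soft enolisation: O-silylation of the s-cis enone followed by γ-deprotonation gives the extended dienol ether with oxygen cis to C2 and an E vinyl sulfide. The α′ proton on C9 is tertiary and flanked by quaternary C8, so it is not removed.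

Step 19
Reactants: 27 triene
Product: 28 tetracycle with C10 silyl ether, 1-ene, 3β-phenylthio group and C4 methyl ester
Conditions: toluene (degassed), BHT, trace Et3N, 120 °C, sealed tube
Reagents that add atoms: none
Why: Concerted, asynchronous intramolecular Diels–Alder reaction; the closest known type is the thermal cyclisation of 1,3,8-nonatrienes to hydrindenes. Ring B closes as the five-membered ring across the tether C9–C8–C6 and ring A as the new cyclohexene, forming C5–C10 and C3–C4; the tether-imposed regiochemistry is the one the sulfur terminus favours electronically. C4 follows from the Z-enoate (C19 cis to C6, suprafacial), and C3 from the E vinyl sulfide (outside sulfur ends cis to outside C9, so 3β). C5 is controlled by C6: allylic 1,3-strain with the cis ester holds H6 in the alkene plane, so C8 delivers the diene anti to C7. C10 is set by which diene face is reached: in the required anti transition state the tether and ester are exo, the α-methyl is endo, and the inside silyloxy group ends on the face of C19. The selectivity needed is anti (trans-fused) over syn, and this point is the main uncertainty of the route. It is supported by the C6 conformer, by the exo-carbonyl preference of α-methyl acrylates, and by the rigid bicyclooctane, which holds C10 axial on ring C so that the syn transition state would push the diene C1–H over the axial hydrogens on C12 and C14.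

Step 20
Reactants: 28 tetracycle
Product: 30 19→10 lactone sulfide (3β-SPh and 1-ene), via C10 alcohol 29 (not isolated)
Conditions: K2CO3, MeOH, rt to 45 °C
Reagents that add atoms: none
Why: Base-catalysed methanolysis removes the tertiary trimethylsilyl ether while the two tert-butyldimethylsilyl ethers stay; the C10 alkoxide is cis-1,3 to the C19 ester and closes the γ-lactone by acyl substitution.

Step 21
Reactants: 30 19→10 lactone sulfide
Product: 33 1β-hydroxy-2-ene lactone, via sulfoxide 31 (not isolated), via sulfenate ester 32 (not isolated)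
Conditions: mCPBA (1.0 equiv), CH2Cl2, −78 °C; then P(OMe)3, MeOH, rt to 40 °C
Reagents that add atoms: 3-chloroperoxybenzoic acid, OOC(=O)c1cccc(Cl)c1
Why: Mislow–Evans rearrangement: sulfur is oxidised much faster than either alkene, and the allylic sulfoxide undergoes a suprafacial [2,3] shift that carries β-sulfur at C3 to β-oxygen at C1; the phosphite cleaves the S–O bond and drives the equilibrium.

Step 22
Reactants: 33 1β-hydroxy-2-ene lactone
Product: 34 2β,3β-epoxy-1β-ol (bis-silyl ether)
Conditions: VO(acac)2 (cat.), t-BuOOH, CH2Cl2, 0 °C to rt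
Reagents that add atoms: tert-butyl hydroperoxide, CC(C)(C)OO
Why: Vanadium-catalysed directed epoxidation delivers oxygen syn to the allylic 1β-hydroxyl, and the lactone also blocks the α face. The 16-ene has no free hydroxyl next to it and is left alone.

Step 23
Reactants: 34 2β,3β-epoxy-1β-ol (bis-silyl ether)
Product: 35 triol (1β-OH, C7–OH, 13-OH)
Conditions: HF·pyridine, pyridine, THF, 0 °C to rt
Reagents that add atoms: none
Why: Fluoride cleaves the primary and the tertiary silyl ether; buffering with pyridine should protect the oxirane and the 13-hydroxy-16-ene unit from acid.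

Step 24
Reactants: 35 triol
Product: 37 target gibberellin (number 93 of the A series), via C7 aldehyde 36 (not isolated)
Conditions: TEMPO (cat.), PhI(OAc)2, MeCN–aqueous pH 7 buffer, rt
Reagents that add atoms: water, O
Why: Oxoammonium oxidation is selective for the primary alcohol over the hindered secondary C1 and tertiary C13 alcohols; the aldehyde hydrate is oxidised on to the acid in the same flask.

## Compound list

1 | 4-(hydroxymethyl)cyclohexan-1-one | O=C1CCC(CO)CC1 | starting material
2 | 4-[(tert-butyldiphenylsilyloxy)methyl]cyclohexan-1-one | O=C1CCC(CO[Si](c2ccccc2)(c2ccccc2)C(C)(C)C)CC1 | intermediate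
3 | (R)-tert-butyldiphenyl{[4-(trimethylsilyloxy)cyclohex-3-en-1-yl]methoxy}silane | C[Si](C)(C)OC1=CC[C@H](CO[Si](c2ccccc2)(c2ccccc2)C(C)(C)C)CC1 | intermediate
4 | (R)-4-[(tert-butyldiphenylsilyloxy)methyl]cyclohex-2-en-1-one | O=C1CC[C@@H](CO[Si](c2ccccc2)(c2ccccc2)C(C)(C)C)C=C1 | intermediate
5 | 1-(tert-butyldimethylsilyloxy)-1-methoxyethene | C=C(OC)O[Si](C)(C)C(C)(C)C | starting material
6 | methyl 2-[(1S,6R)-3-(tert-butyldimethylsilyloxy)-6-[(tert-butyldiphenylsilyloxy)methyl]cyclohex-2-en-1-yl]acetate | COC(=O)C[C@@H]1C=C(O[Si](C)(C)C(C)(C)C)CC[C@H]1CO[Si](c2ccccc2)(c2ccccc2)C(C)(C)C | intermediate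
7 | methyl 2-[(6R)-6-[(tert-butyldiphenylsilyloxy)methyl]-3-oxocyclohex-1-en-1-yl]acetate | COC(=O)CC1=CC(=O)CC[C@H]1CO[Si](c2ccccc2)(c2ccccc2)C(C)(C)C | intermediate
8 | tributyl(propa-1,2-dien-1-yl)stannane | C=C=C[Sn](CCCC)(CCCC)CCCC | starting material
9 | methyl 2-[(1R,2R)-2-[(tert-butyldiphenylsilyloxy)methyl]-5-oxo-1-(prop-2-yn-1-yl)cyclohexyl]acetate | C#CC[C@]1(CC(=O)OC)CC(=O)CC[C@H]1CO[Si](c2ccccc2)(c2ccccc2)C(C)(C)C | intermediate
10 | methyl 2-[(1R,2R)-2-(hydroxymethyl)-5-oxo-1-(prop-2-yn-1-yl)cyclohexyl]acetate (hydroxy ester, not isolated) | C#CC[C@]1(CC(=O)OC)CC(=O)CC[C@H]1CO | intermediate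
11 | cis-fused keto δ-lactone (4a-propargyl-hexahydroisochromene-3,6-dione, propargyl cis to the ring-fusion hydrogen) | C#CC[C@]2(CC(=O)OC3)CC(=O)CC[C@H]23 | intermediate
12 | tricyclic hydroxy lactone (13-hydroxy-16-methylene bicyclo[3.2.1]octane, δ-lactone C5(=O)–O–C10) | C=C1C[C@]2(CC(=O)OC3)C[C@@]1(O)CC[C@H]23 | intermediate
13 | formaldehyde | C=O | starting material
14 | C6-hydroxymethyl lactone diol (C7 on the face of C15) | C=C1C[C@]2([C@@H](CO)C(=O)OC3)C[C@@]1(O)CC[C@H]23 | intermediate
15 | bis-silyl lactone (C7–OTBS, C13–OTBS) | C=C1C[C@]2([C@@H](CO[Si](C)(C)C(C)(C)C)C(=O)OC3)C[C@@]1(O[Si](C)(C)C(C)(C)C)CC[C@H]23 | intermediate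
16 | lactol (C5 hemiacetal) | C=C1C[C@]2([C@@H](CO[Si](C)(C)C(C)(C)C)C(O)OC3)C[C@@]1(O[Si](C)(C)C(C)(C)C)CC[C@H]23 | intermediate
17 | methyl 2-[bis(2,2,2-trifluoroethoxy)phosphoryl]propanoate | COC(=O)C(C)P(=O)(OCC(F)(F)F)OCC(F)(F)F | starting material
18 | (Z)-enoate alcohol (free C10 hydroxyl) | C=C1C[C@]2([C@@H](CO[Si](C)(C)C(C)(C)C)/C=C(/C)C(=O)OC)C[C@@]1(O[Si](C)(C)C(C)(C)C)CC[C@H]2CO | intermediate
19 | C10 aldehyde | C=C1C[C@]2([C@@H](CO[Si](C)(C)C(C)(C)C)/C=C(/C)C(=O)OC)C[C@@]1(O[Si](C)(C)C(C)(C)C)CC[C@H]2C=O | intermediate
20 | propargyl bromide | C#CCBr | starting material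
21 | thiophenol | Sc1ccccc1 | starting material
22 | phenyl prop-2-yn-1-yl sulfide | C#CCSc1ccccc1 | intermediate
23 | (E)-[3-(phenylthio)prop-1-enyl]zirconocene chloride (not isolated) | Cl[Zr](/C=C/CSc1ccccc1)(C1C=CC=C1)C1C=CC=C1 | intermediate
24 | (E)-(3-iodoprop-2-en-1-yl) phenyl sulfide | I/C=C/CSc1ccccc1 | intermediate
25 | allylic alcohol (C10 carbinol, both epimers) | C=C1C[C@]2([C@@H](CO[Si](C)(C)C(C)(C)C)/C=C(/C)C(=O)OC)C[C@@]1(O[Si](C)(C)C(C)(C)C)CC[C@H]2C(O)/C=C/CSc1ccccc1 | intermediate
26 | (E)-enone (C10 ketone) | C=C1C[C@]2([C@@H](CO[Si](C)(C)C(C)(C)C)/C=C(/C)C(=O)OC)C[C@@]1(O[Si](C)(C)C(C)(C)C)CC[C@H]2C(=O)/C=C/CSc1ccccc1 | intermediate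
27 | triene: C10 trimethylsilyloxy 3-phenylthio diene on C9, (Z)-enoate arm on C8 | C=C1C[C@]2([C@@H](CO[Si](C)(C)C(C)(C)C)/C=C(/C)C(=O)OC)C[C@@]1(O[Si](C)(C)C(C)(C)C)CC[C@H]2/C(O[Si](C)(C)C)=C/C=C/Sc1ccccc1 | intermediate
28 | tetracycle with C10 silyl ether, 1-ene, 3β-phenylthio group and C4 methyl ester | C=C1C[C@]23C[C@@]1(O[Si](C)(C)C(C)(C)C)CC[C@H]2[C@]1(O[Si](C)(C)C)C=C[C@H](Sc2ccccc2)[C@@](C)(C(=O)OC)[C@H]1[C@@H]3CO[Si](C)(C)C(C)(C)C | intermediate
29 | C10 alcohol methyl ester (not isolated) | C=C1C[C@]23C[C@@]1(O[Si](C)(C)C(C)(C)C)CC[C@H]2[C@]1(O)C=C[C@H](Sc2ccccc2)[C@@](C)(C(=O)OC)[C@H]1[C@@H]3CO[Si](C)(C)C(C)(C)C | intermediate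
30 | 19→10 lactone sulfide (3β-SPh, 1-ene) | C=C1C[C@]23C[C@@]1(O[Si](C)(C)C(C)(C)C)CC[C@H]2[C@@]12OC(=O)[C@@](C)([C@H]1[C@@H]3CO[Si](C)(C)C(C)(C)C)[C@@H](Sc1ccccc1)C=C2 | intermediate
31 | allylic sulfoxide (not isolated, both sulfur epimers) | C=C1C[C@]23C[C@@]1(O[Si](C)(C)C(C)(C)C)CC[C@H]2[C@@]12OC(=O)[C@@](C)([C@H]1[C@@H]3CO[Si](C)(C)C(C)(C)C)[C@@H](S(=O)c1ccccc1)C=C2 | intermediate
32 | C1 sulfenate ester (not isolated) | C=C1C[C@]23C[C@@]1(O[Si](C)(C)C(C)(C)C)CC[C@H]2[C@@]12OC(=O)[C@@](C)([C@H]1[C@@H]3CO[Si](C)(C)C(C)(C)C)C=C[C@H]2OSc1ccccc1 | intermediate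
33 | 1β-hydroxy-2-ene lactone | C=C1C[C@]23C[C@@]1(O[Si](C)(C)C(C)(C)C)CC[C@H]2[C@@]12OC(=O)[C@@](C)([C@H]1[C@@H]3CO[Si](C)(C)C(C)(C)C)C=C[C@H]2O | intermediate
34 | 2β,3β-epoxy-1β-ol bis-silyl ether | C=C1C[C@]23C[C@@]1(O[Si](C)(C)C(C)(C)C)CC[C@H]2[C@@]12OC(=O)[C@@](C)([C@H]1[C@@H]3CO[Si](C)(C)C(C)(C)C)[C@H]1O[C@H]1[C@H]2O | intermediate
35 | triol (7-hydroxy analogue of the target) | C=C1C[C@]23C[C@@]1(O)CC[C@H]2[C@@]12OC(=O)[C@@](C)([C@H]1[C@@H]3CO)[C@H]1O[C@H]1[C@H]2O | intermediate
36 | C7 aldehyde (not isolated) | C=C1C[C@]23C[C@@]1(O)CC[C@H]2[C@@]12OC(=O)[C@@](C)([C@H]1[C@@H]3C=O)[C@H]1O[C@H]1[C@H]2O | intermediate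
37 | target gibberellin (number 93 of the A series): 1β,13-dihydroxy-2β,3β-epoxy 19,10-lactone 7-carboxylic acid of the 20-norgibberell-16-ene skeleton, α and β as in the usual gibberellin drawing | C=C1C[C@]23C[C@@]1(O)CC[C@H]2[C@@]12OC(=O)[C@@](C)([C@H]1[C@@H]3C(=O)O)[C@H]1O[C@H]1[C@H]2O | target

## Step count and least certain steps

Total: 24 steps. Longest linear sequence: 22 steps (steps 1–13 and 16–24); steps 14–15 make the side fragment 24.

**Step 19 (key step).** The most likely failure is poor selectivity between the anti and syn transition states, giving the cis-fused adduct by addition to the other face of the diene at C10. In the required arrangement the inside silyloxy group lies near C11 and the ester has to be exo, and neither preference is large. A second risk is slow cycloaddition at the fully substituted diene terminus, leaving time for desilylation of the dienol ether. Fallback: add a second, temporary tether that allows only the exo-carboxyl geometry. Starting from enone 26, the methyl ester is cleaved with Me3SnOH (1,2-dichloroethane, 70 °C) to the keto acid F1. Treatment with iPr2Si(OTf)2 and Et3N converts the acid into a silyl ester and, by γ-enolisation onto the same silicon, the ketone into the dienol ether, giving the ten-membered silylene triene F2. Heating gives the bridged adduct F3; because O10 and C19 are tied together, the carboxyl can only be exo, which enforces the trans fusion. Et3N·3HF removes the silylene to give hydroxy acid F4, and carbodiimide lactonisation (EDC, DMAP) returns to the route at lactone 30.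

**Step 6.** The allenylstannane may add 1,2, may transfer an allenyl instead of a propargyl group, or may fail at the crowded β,β-disubstituted position while TiCl4 attacks the ester and silyl ether. Fallback: from enone 7, Hosomi–Sakurai allylation (allyltrimethylsilane, TiCl4, −78 °C), with the same facial course, gives the allyl ketone F5. Ozonolysis (O3, then Me2S) gives the aldehyde F6, and Ohira–Bestmann homologation (dimethyl 1-diazo-2-oxopropylphosphonate, K2CO3, MeOH) returns to the route at 9.

**Step 9.** Facial selectivity in the C–C bond formation at C6 may be low or reversed if the lactone enolate does not keep the chair assumed; retro-aldol loss or dehydration to the α-methylene lactone is a further risk. Fallback: from lactone 12, if the step gives mainly the C6 epimer F7, that compound is deprotonated with excess LiN(iPr)2 to the alkoxide-enolate and protonated kinetically at −78 °C. The proton then enters on the face that formaldehyde took, which inverts C6 and returns to the route at diol 14. Control is thereby moved from the alkylation to a protonation.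

**Step 12.** Opening of the lactol may be slow under the cold conditions needed for Z-selectivity, and the liberated C10 alkoxide may add back to the new enoate (oxa-Michael closure to a tetrahydropyran). Fallback: from lactone 15, aminolysis with MeNH(OMe)·HCl and Me3Al gives the hydroxy Weinreb amide F8. Silylation (Et3SiCl, imidazole) gives the triethylsilyl ether F9, and iBu2AlH reduction gives the aldehyde F10. Still–Gennari olefination with 17 gives the silyl-protected (Z)-enoate F11, and selective removal of the triethylsilyl group (PPTS, MeOH, 0 °C) returns to the route at alcohol 18.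

## Further compounds

F1 | step 19 | keto acid (C19 acid of enone 26) | C=C1C[C@]2([C@@H](CO[Si](C)(C)C(C)(C)C)/C=C(/C)C(=O)O)C[C@@]1(O[Si](C)(C)C(C)(C)C)CC[C@H]2C(=O)/C=C/CSc1ccccc1
F2 | step 19 | diisopropylsilylene-tethered triene (silyl ester at C19, silyl dienol ether at C10) | C=C1C[C@]2([C@@H](CO[Si](C)(C)C(C)(C)C)/C=C(/C)C(=O)O[Si](C(C)C)(C(C)C)O/C3=C\C=C\Sc4ccccc4)C[C@@]1(O[Si](C)(C)C(C)(C)C)CC[C@H]23
F3 | step 19 | silylene-bridged cycloadduct (O10–Si–O–C19) | C=C1C[C@]23C[C@@]1(O[Si](C)(C)C(C)(C)C)CC[C@H]2[C@@]12O[Si](C(C)C)(C(C)C)OC(=O)[C@@](C)([C@H]1[C@@H]3CO[Si](C)(C)C(C)(C)C)[C@@H](Sc1ccccc1)C=C2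
F4 | step 19 | 10-hydroxy 19-acid | C=C1C[C@]23C[C@@]1(O[Si](C)(C)C(C)(C)C)CC[C@H]2[C@]1(O)C=C[C@H](Sc2ccccc2)[C@@](C)(C(=O)O)[C@H]1[C@@H]3CO[Si](C)(C)C(C)(C)C
F5 | step 6 | allyl ketone (allyl in place of propargyl in 9) | C=CC[C@]1(CC(=O)OC)CC(=O)CC[C@H]1CO[Si](c2ccccc2)(c2ccccc2)C(C)(C)C
F6 | step 6 | keto aldehyde from ozonolysis | O=CC[C@]1(CC(=O)OC)CC(=O)CC[C@H]1CO[Si](c2ccccc2)(c2ccccc2)C(C)(C)C
F7 | step 9 | C6 epimer of diol 14 | C=C1C[C@]2([C@H](CO)C(=O)OC3)C[C@@]1(O)CC[C@H]23
F8 | step 12 | hydroxy Weinreb amide | C=C1C[C@]2([C@@H](CO[Si](C)(C)C(C)(C)C)C(=O)N(C)OC)C[C@@]1(O[Si](C)(C)C(C)(C)C)CC[C@H]2CO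
F9 | step 12 | C10 triethylsilyl ether of the Weinreb amide | C=C1C[C@]2([C@@H](CO[Si](C)(C)C(C)(C)C)C(=O)N(C)OC)C[C@@]1(O[Si](C)(C)C(C)(C)C)CC[C@H]2CO[Si](CC)(CC)CC
F10 | step 12 | C5 aldehyde with C10 triethylsilyl ether | C=C1C[C@]2([C@@H](CO[Si](C)(C)C(C)(C)C)C=O)C[C@@]1(O[Si](C)(C)C(C)(C)C)CC[C@H]2CO[Si](CC)(CC)CC
F11 | step 12 | (Z)-enoate with C10 triethylsilyl ether | C=C1C[C@]2([C@@H](CO[Si](C)(C)C(C)(C)C)/C=C(/C)C(=O)OC)C[C@@]1(O[Si](C)(C)C(C)(C)C)CC[C@H]2CO[Si](CC)(CC)CC
A1 | alternative 1 | steviol | C=C1C[C@]23C[C@@]1(O)CC[C@H]2[C@]1(C)CCC[C@@](C)(C(=O)O)[C@H]1CC3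
A2 | alternative 1 | C20 gibberellin diacid, number 53 of the A series (13-hydroxy, C20 methyl on C10, 7,19-dioic acid) | C=C1C[C@]23C[C@@]1(O)CC[C@H]2[C@]1(C)CCC[C@@](C)(C(=O)O)[C@H]1[C@@H]3C(=O)O
A3 | alternative 2 | β-propargyl cyclopentenone with silyloxymethyl group | C#CCC1=CC(=O)C[C@@H]1CO[Si](C)(C)C(C)(C)C
A4 | alternative 2 | 2-(trimethylsilyloxy)buta-1,3-diene | C=CC(=C)O[Si](C)(C)C
A5 | alternative 2 | cis-hydrindanone with quaternary C8 propargyl group and C13 silyl enol ether | C#CC[C@]23CC(O[Si](C)(C)C)=CC[C@H]2C(=O)C[C@@H]3CO[Si](C)(C)C(C)(C)C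
A6 | alternative 3 | 16-oxo-17-nor 1-ene lactone methyl ester, 13-trimethylsilyl ether | O=C1C[C@]23C[C@@]1(O[Si](C)(C)C)CC[C@H]2[C@@]12OC(=O)[C@@](C)([C@H]1[C@@H]3C(=O)OC)CC=C2
A7 | alternative 3 | 16-oxo-17-nor analogue of the target gibberellin as 13-trimethylsilyl ether methyl ester | O=C1C[C@]23C[C@@]1(O[Si](C)(C)C)CC[C@H]2[C@@]12OC(=O)[C@@](C)([C@H]1[C@@H]3C(=O)OC)[C@H]1O[C@H]1[C@H]2O
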